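**Plan**
1. Numbering: C1 lactone carbonyl, C5 lactone carbinol, C6=C7, C8, carbinols C9, C11 and C13, styryl C14=C15. The retrosynthesis cuts C6=C7 (cross-metathesis), then C13–C14 (styrylzinc addition), then ties C7 and C13 together as the alkene of a cycloheptene.
2. Enabling feature: C7–C13 is a seven-carbon run whose oxygens on C9 and C11 are anti, which means trans on a ring. It maps onto the carbocycle of 8-oxabicyclo[3.2.1]oct-6-en-3-one, where furan delivers C7, C8, C9, C13 and O9 and an acetone unit delivers C10, C11, C12 and O11 (cuts C9–C10 and C12–C13).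
3. Forward: a [4+3] cycloaddition closes the bridged bicycle, followed by exo hydride delivery, silylation and ligand-controlled nickel hydride opening of one bridgehead C–O bond. A second, identical silyl group makes the cycloheptene C2-symmetric, so one ozonolysis with methanol capture gives a single aldehyde–ester.
4. Chain: C7 methylenation, C13 ester to aldehyde, styryl addition, silylation, cross-metathesis with the (R)-6-vinyl lactone (its ring closed separately by ring-closing metathesis), desilylation.
5. Stereochemistry: C9/C11 anti comes from the bicycle plus exo hydride attack, and their absolute sense from BINAP. C13 comes from the MIB-catalysed addition and C5 from allylboration of acrolein. The E alkenes come from syn hydroboration (C14=C15) and thermodynamic metathesis (C6=C7).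

Key step: step 1

Assumption: the ligand antipodes written in steps 4 and 9, (R)-BINAP and (−)-MIB, are taken to give the drawn configurations; if either induces the opposite sense, its commercially available antipode is used and nothing else changes.

**Step 1**
Reactants: 1 furan; 2 1,1,3,3-tetrabromopropan-2-one
Product: 5 meso-8-oxabicyclo[3.2.1]oct-6-en-3-one, via dibromo-oxyallyl cation 3 (not isolated), via 2,4-dibromo cycloadduct 4 (not isolated)
Conditions: Zn–Cu couple, furan (excess), THF, −10 °C → rt; then Zn–Cu couple, NH4Cl, MeOH, −78 °C → rt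
Reagents that add atoms: none
Why: Zinc transfers two electrons to 2 and one bromide leaves from each α-carbon, giving the dibromo-oxyallyl cation 3, a three-carbon 2π component that adds across C2 and C5 of furan, the 4π component, in a [4+3] cycloaddition of the oxyallyl cation/furan type, either in concert or through a furan-stabilised cation that collapses at once. The seven-membered carbocycle C7–C13 closes intermolecularly by this two-bond cycloaddition (C9–C10 and C12–C13), and the furan oxygen remains as the one-atom bridge between C9 and C13. The only stereocentres that last are the bridgeheads C9 and C13: a one-atom bridge can span the ring on one face only, so they are cis by geometry and 5 is meso, while the C–Br centres of 4 do not matter because the second portion of Zn–Cu with NH4Cl replaces both bromines by hydrogen. The step needs periselectivity for [4+3] over electrophilic substitution at furan C2 and over a second addition: the two bromines kept on 3 raise its electrophilicity enough to engage the weakly nucleophilic aromatic diene, the symmetry of both partners removes any regiochemical question, and excess furan intercepts 3 before it decays. The loss of furan aromaticity is paid for by two new C–C σ-bonds and the regenerated ketone.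

**Step 2**
Reactants: 5 meso-8-oxabicyclo[3.2.1]oct-6-en-3-one
Product: 6 meso-8-oxabicyclo[3.2.1]oct-6-en-3-endo-ol (axial OH trans to the oxygen bridge)
Conditions: LiBH(s-Bu)3, THF, −78 °C; then NaOH, H2O2, 0 °C
Reagents that add atoms: none
Why: Diastereoselective ketone reduction by a bulky trialkylborohydride: the endo face of C11 is screened by the C7=C8 bridge, so hydride should arrive from the exo face beside the oxygen bridge (equatorial attack on the pyranone chair) and leave the hydroxyl axial, endo and trans to the bridging oxygen across the carbocycle, which is the later C9/C11 anti relation.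

**Step 3**
Reactants: 6 meso-8-oxabicyclo[3.2.1]oct-6-en-3-endo-ol
Product: 7 meso-3-endo-(tert-butyldimethylsilyloxy)-8-oxabicyclo[3.2.1]oct-6-ene
Conditions: TBSCl, imidazole, DMF, rt
Reagents that add atoms: tert-butyldimethylsilyl chloride, CC(C)(C)[Si](C)(C)Cl
Why: Imidazole-promoted silyl ether formation masks the acidic hydroxyl before the aluminium hydride step, touches no stereocentre and keeps the compound meso.

**Step 4**
Reactants: 7 meso-3-endo-(tert-butyldimethylsilyloxy)-8-oxabicyclo[3.2.1]oct-6-ene
Product: 8 (1S,6S)-6-(tert-butyldimethylsilyloxy)cyclohept-3-en-1-ol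
Conditions: Ni(cod)2 (10 mol %), (R)-BINAP (18 mol %), i-Bu2AlH (1.2 equiv, slow addition), toluene, 60 °C; aq. potassium sodium tartrate
Reagents that add atoms: none
Why: Enantioselective reductive ring opening of a meso oxabicyclic alkene under zerovalent-nickel catalysis: the BINAP-bound nickel hydride adds to the exo face of C7=C8 and chooses between the two enantiotopic alkene carbons, hydrogen going to C8 and metal to C7, after which β-oxygen elimination breaks only the C13–O bond, creates C7=C13 and leaves oxygen on C9 with its configuration unchanged, so that the ligand alone fixes the absolute configuration of C9 and C11.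

**Step 5**
Reactants: 8 (1S,6S)-6-(tert-butyldimethylsilyloxy)cyclohept-3-en-1-ol
Product: 9 (4S,6S)-4,6-bis(tert-butyldimethylsilyloxy)cyclohept-1-ene
Conditions: TBSCl, imidazole, DMF, rt
Reagents that add atoms: tert-butyldimethylsilyl chloride, CC(C)(C)[Si](C)(C)Cl
Why: Imidazole-promoted silylation of the free C9 alcohol gives both oxygens the same group, which creates a C2 axis through C10 and the midpoint of C7=C13 and makes the two alkene carbons homotopic, the condition for an unambiguous unsymmetrical cleavage in step 6 (two β-oxygenated aldehydes that differ only in a remote protecting group could not be told apart by a reagent).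

**Step 6**
Reactants: 9 (4S,6S)-4,6-bis(tert-butyldimethylsilyloxy)cyclohept-1-ene
Product: 11 methyl (3R,5R)-3,5-bis(tert-butyldimethylsilyloxy)-7-oxoheptanoate, via α-methoxy hydroperoxide 10 (not isolated)
Conditions: O3, NaHCO3, CH2Cl2–MeOH (5:1), −78 °C; then Ac2O, Et3N, CH2Cl2, 0 °C → rt
Reagents that add atoms: ozone, [O-][O+]=O; methanol, CO
Why: Terminus-differentiating ozonolysis of a cycloalkene: Criegee cleavage in methanol releases one alkene carbon as the aldehyde and captures the other as the α-methoxy hydroperoxide 10, whose acetylation and Et3N-induced loss of acetic acid give the methyl ester, and because C7 and C13 of 9 are homotopic either sense of cleavage gives the same compound (aldehyde carbon labelled C7, ester carbon C13, the labels being interchangeable up to this point) with no stereocentre touched.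

**Step 7**
Reactants: 11 methyl (3R,5R)-3,5-bis(tert-butyldimethylsilyloxy)-7-oxoheptanoate
Product: 12 methyl (3R,5S)-3,5-bis(tert-butyldimethylsilyloxy)oct-7-enoate
Conditions: Ph3PCH3Br, KOt-Bu, THF, 0 °C; then 11, −78 → 0 °C
Reagents that add atoms: methyltriphenylphosphonium bromide, C[P+](c1ccccc1)(c1ccccc1)c1ccccc1.[Br-]
Why: Wittig methylenation: the non-stabilised ylide adds to the aldehyde far faster than to the methyl ester, and a slight deficit of base at low temperature keeps β-elimination of the C9 silyloxy group from competing, no stereocentre being involved.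

**Step 8**
Reactants: 12 methyl (3R,5S)-3,5-bis(tert-butyldimethylsilyloxy)oct-7-enoate
Product: 13 (3R,5S)-3,5-bis(tert-butyldimethylsilyloxy)oct-7-enal
Conditions: i-Bu2AlH (1.1 equiv), CH2Cl2, −78 °C; aq. potassium sodium tartrate
Reagents that add atoms: none
Why: Partial reduction of an ester with i-Bu2AlH: at −78 °C in a non-coordinating solvent a single hydride is delivered and the aldehyde is set free only on aqueous work-up, so over-reduction is avoided and the alkene, the silyl ethers and both stereocentres stay untouched.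

**Step 9**
Reactants: 13 (3R,5S)-3,5-bis(tert-butyldimethylsilyloxy)oct-7-enal; 14 phenylacetylene
Product: 17 (1E,3R,5S,7S)-5,7-bis(tert-butyldimethylsilyloxy)-1-phenyldeca-1,9-dien-3-ol, via styryl(dicyclohexyl)borane 15 (not isolated), via ethyl(styryl)zinc 16 (not isolated)
Conditions: 14, Cy2BH, toluene, 0 °C → rt; Et2Zn, −78 °C; (−)-MIB (5 mol %), then 13, −10 °C; aq. NH4Cl
Reagents that add atoms: none
Why: Catalytic asymmetric alkenylzinc addition: syn hydroboration of 14 fixes the E geometry, boron-to-zinc exchange gives 16, and the zinc amino-alkoxide of (−)-MIB directs styryl transfer to the Si face of the aldehyde, which sets C13 as R, syn to C11, under catalyst control that should override the weak 1,3-bias of the β-silyloxy group.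

**Step 10**
Reactants: 17 (1E,3R,5S,7S)-5,7-bis(tert-butyldimethylsilyloxy)-1-phenyldeca-1,9-dien-3-ol
Product: 18 [(1E,3R,5R,7S)-3,5,7-tris(tert-butyldimethylsilyloxy)deca-1,9-dien-1-yl]benzene
Conditions: TBSCl, imidazole, DMAP (cat.), DMF, rt
Reagents that add atoms: tert-butyldimethylsilyl chloride, CC(C)(C)[Si](C)(C)Cl
Why: Imidazole-promoted silylation caps the allylic alcohol so that it can neither guide ruthenium to the neighbouring styryl alkene nor be isomerised in step 14, adds steric cover to that alkene and lets all three ethers fall in one final operation.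

**Step 11**
Reactants: 19 acrolein
Product: 21 (R)-hexa-1,5-dien-3-ol, via diisopinocampheylborinate 20 (not isolated)
Conditions: (+)-Ipc2B(allyl) (from (−)-α-pinene), Et2O, −100 → −78 °C; then NaOH, H2O2, 0 °C → rt
Reagents that add atoms: (+)-B-allyldiisopinocampheylborane, C=CCB([C@H]1C[C@H]2C[C@@H]([C@@H]1C)C2(C)C)[C@H]1C[C@H]2C[C@@H]([C@@H]1C)C2(C)C
Why: Brown asymmetric allylboration through a chair-like six-membered transition state in which the isopinocampheyl groups expose one aldehyde face, which should give the R carbinol (future C5), 1,2-addition being the only course open to an allylborane on an enal.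

**Step 12**
Reactants: 21 (R)-hexa-1,5-dien-3-ol
Product: 22 (R)-hexa-1,5-dien-3-yl acrylate
Conditions: acryloyl chloride, Et3N, DMAP (cat.), CH2Cl2, 0 °C
Reagents that add atoms: acryloyl chloride, C=CC(=O)Cl
Why: Esterification with an acid chloride acylates oxygen without touching the C5–O bond, so the configuration is retained.

**Step 13**
Reactants: 22 (R)-hexa-1,5-dien-3-yl acrylate
Product: 23 (R)-6-vinyl-5,6-dihydro-2H-pyran-2-one
Conditions: RuCl2(PCy3)2(=CHPh) (first-generation Grubbs catalyst, 10 mol %), Ti(Oi-Pr)4 (30 mol %), CH2Cl2 (dilute), reflux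
Reagents that add atoms: none
Why: Ring-closing metathesis: the catalyst loads on the unhindered homoallylic terminal alkene and closes onto the acrylate to the six-membered lactone, in preference to the five-membered butenolide that would require the more hindered vinyl group next to the ester oxygen, and the stereocentre is not involved.

**Step 14**
Reactants: 18 [(1E,3R,5R,7S)-3,5,7-tris(tert-butyldimethylsilyloxy)deca-1,9-dien-1-yl]benzene; 23 (R)-6-vinyl-5,6-dihydro-2H-pyran-2-one
Product: 24 (6R)-6-[(1E,4S,6R,8R,9E)-4,6,8-tris(tert-butyldimethylsilyloxy)-10-phenyldeca-1,9-dien-1-yl]-5,6-dihydro-2H-pyran-2-one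
Conditions: RuCl2(H2IMes)(=CH-C6H4-2-Oi-Pr) (second-generation Hoveyda–Grubbs catalyst, 5–10 mol %), 23 (2.5 equiv), CH2Cl2, 40 °C
Reagents that add atoms: none
Why: Olefin cross-metathesis between a fast-reacting unhindered terminal alkene and a slowly homodimerising vinyl group next to an ester oxygen favours the hetero-coupled product and gives E-C6=C7 under thermodynamic control, while the endocyclic enoate and the 1,2-disubstituted styryl alkene shielded by the C13 silyloxy group are expected to stay out.

**Step 15**
Reactants: 24 (6R)-6-[(1E,4S,6R,8R,9E)-4,6,8-tris(tert-butyldimethylsilyloxy)-10-phenyldeca-1,9-dien-1-yl]-5,6-dihydro-2H-pyran-2-one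
Product: 25 (6R)-6-[(1E,4S,6R,8R,9E)-4,6,8-trihydroxy-10-phenyldeca-1,9-dien-1-yl]-5,6-dihydro-2H-pyran-2-one
Conditions: HF·pyridine, pyridine, THF, 0 °C → rt
Reagents that add atoms: none
Why: Fluoride-driven desilylation in a pyridine-buffered, only weakly acidic medium should remove the three secondary silyl ethers without base-induced opening or elimination of the dihydropyranone and without ionising the cinnamyl-type C13 alcohol, so that all four stereocentres are carried through.

**Compound list**
1 | furan | c1ccoc1 | starting material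
2 | 1,1,3,3-tetrabromopropan-2-one | O=C(C(Br)Br)C(Br)Br | starting material
3 | 1,3-dibromo-2-oxidoallyl cation (written free of zinc) | [O-]C(=CBr)[CH+]Br | intermediate
4 | 2,4-dibromo-8-oxabicyclo[3.2.1]oct-6-en-3-one (cis bridgeheads; C–Br epimers, left open) | O=C1C(Br)[C@H]2C=C[C@@H](C1Br)O2 | intermediate
5 | meso-8-oxabicyclo[3.2.1]oct-6-en-3-one | O=C1C[C@H]2C=C[C@@H](C1)O2 | intermediate
6 | meso-8-oxabicyclo[3.2.1]oct-6-en-3-endo-ol (axial OH, trans to the oxygen bridge) | C1=C[C@H]2C[C@@H](O)C[C@@H]1O2 | intermediate
7 | meso-3-endo-(tert-butyldimethylsilyloxy)-8-oxabicyclo[3.2.1]oct-6-ene | C1=C[C@H]2C[C@@H](O[Si](C)(C)C(C)(C)C)C[C@@H]1O2 | intermediate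
8 | (1S,6S)-6-(tert-butyldimethylsilyloxy)cyclohept-3-en-1-ol | C1=CC[C@H](O)C[C@@H](O[Si](C)(C)C(C)(C)C)C1 | intermediate
9 | (4S,6S)-4,6-bis(tert-butyldimethylsilyloxy)cyclohept-1-ene | C1=CC[C@H](O[Si](C)(C)C(C)(C)C)C[C@@H](O[Si](C)(C)C(C)(C)C)C1 | intermediate
10 | (3R,5R)-3,5-bis(tert-butyldimethylsilyloxy)-7-hydroperoxy-7-methoxyheptanal (epimers at the peroxyacetal carbon) | O=CC[C@H](O[Si](C)(C)C(C)(C)C)C[C@@H](O[Si](C)(C)C(C)(C)C)CC(OC)OO | intermediate
11 | methyl (3R,5R)-3,5-bis(tert-butyldimethylsilyloxy)-7-oxoheptanoate | O=CC[C@H](O[Si](C)(C)C(C)(C)C)C[C@@H](O[Si](C)(C)C(C)(C)C)CC(=O)OC | intermediate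
12 | methyl (3R,5S)-3,5-bis(tert-butyldimethylsilyloxy)oct-7-enoate | C=CC[C@H](O[Si](C)(C)C(C)(C)C)C[C@@H](O[Si](C)(C)C(C)(C)C)CC(=O)OC | intermediate
13 | (3R,5S)-3,5-bis(tert-butyldimethylsilyloxy)oct-7-enal | C=CC[C@H](O[Si](C)(C)C(C)(C)C)C[C@@H](O[Si](C)(C)C(C)(C)C)CC=O | intermediate
14 | phenylacetylene | C#Cc1ccccc1 | starting material
15 | dicyclohexyl[(E)-2-phenylethenyl]borane | C1CCCCC1B(/C=C/c1ccccc1)C1CCCCC1 | intermediate
16 | ethyl[(E)-2-phenylethenyl]zinc | CC[Zn]/C=C/c1ccccc1 | intermediate
17 | (1E,3R,5S,7S)-5,7-bis(tert-butyldimethylsilyloxy)-1-phenyldeca-1,9-dien-3-ol | C=CC[C@H](O[Si](C)(C)C(C)(C)C)C[C@@H](O[Si](C)(C)C(C)(C)C)C[C@@H](O)/C=C/c1ccccc1 | intermediate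
18 | [(1E,3R,5R,7S)-3,5,7-tris(tert-butyldimethylsilyloxy)deca-1,9-dien-1-yl]benzene | C=CC[C@H](O[Si](C)(C)C(C)(C)C)C[C@@H](O[Si](C)(C)C(C)(C)C)C[C@@H](O[Si](C)(C)C(C)(C)C)/C=C/c1ccccc1 | intermediate
19 | acrolein | C=CC=O | starting material
20 | (R)-hexa-1,5-dien-3-yl diisopinocampheylborinate | C=CC[C@H](C=C)OB([C@H]1C[C@H]2C[C@@H]([C@@H]1C)C2(C)C)[C@H]1C[C@H]2C[C@@H]([C@@H]1C)C2(C)C | intermediate
21 | (R)-hexa-1,5-dien-3-ol | C=CC[C@H](C=C)O | intermediate
22 | (R)-hexa-1,5-dien-3-yl acrylate | C=CC[C@H](C=C)OC(=O)C=C | intermediate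
23 | (R)-6-vinyl-5,6-dihydro-2H-pyran-2-one | O=C1C=CC[C@H](C=C)O1 | intermediate
24 | (6R)-6-[(1E,4S,6R,8R,9E)-4,6,8-tris(tert-butyldimethylsilyloxy)-10-phenyldeca-1,9-dien-1-yl]-5,6-dihydro-2H-pyran-2-one | O=C1C=CC[C@H](/C=C/C[C@H](O[Si](C)(C)C(C)(C)C)C[C@@H](O[Si](C)(C)C(C)(C)C)C[C@@H](O[Si](C)(C)C(C)(C)C)/C=C/c2ccccc2)O1 | intermediate
25 | (6R)-6-[(1E,4S,6R,8R,9E)-4,6,8-trihydroxy-10-phenyldeca-1,9-dien-1-yl]-5,6-dihydro-2H-pyran-2-one | O=C1C=CC[C@H](/C=C/C[C@H](O)C[C@@H](O)C[C@@H](O)/C=C/c2ccccc2)O1 | target

**Totals:** 15 steps. The longest linear sequence is 12 steps (steps 1–10, 14, 15). The lactone arm (steps 11–13) is convergent.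

**Steps most likely to fail**

Step 9. The risk is insufficient facial selectivity, because the catalyst has to work against the intrinsic 1,3-bias of the β-silyloxy aldehyde, together with competing ethyl transfer from zinc. The fallback sets C13 by ketone reduction instead of by C–C bond formation.
- It starts from 13. Phenylacetylene 14 is deprotonated with n-BuLi (THF, −78 °C) to lithium phenylacetylide F1.
- Its addition to 13 gives the C13-epimeric propargylic alcohols F2.
- Dess–Martin periodinane oxidises these to the ynone F3.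
- Noyori transfer hydrogenation with RuCl[(R,R)-TsDPEN](p-cymene) in i-PrOH should give the (13R)-propargylic alcohol F4, whatever the resident stereocentres.
- Hydroxyl-directed trans reduction with NaAlH2(OCH2CH2OMe)2 in THF returns to the route at 17.

Step 14. The risk is slow engagement of the electron-poor, hindered vinyl lactone, which would let self-metathesis of the chain alkene and metathesis at the styryl alkene compete. The fallback builds the lactone on the chain.
- It starts from 18. Cross-metathesis with a large excess of crotonaldehyde under RuCl2(H2IMes)(=CH-C6H4-2-Oi-Pr) gives the (E)-enal F5.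
- (+)-Ipc2B(allyl) adds to it to give the diisopinocampheylborinate F6.
- NaOH/H2O2 work-up releases the (5R)-homoallylic alcohol F7.
- Acryloyl chloride/Et3N gives the acrylate F8.
- Ring-closing metathesis with RuCl2(PCy3)2(=CHPh), a catalyst that leaves 1,2-disubstituted alkenes alone, returns to the route at 24.

Step 6. The risk is β-elimination of a silyloxy group from the aldehyde during the Ac2O/Et3N stage, or incomplete methanol capture during cleavage. The fallback uses the homotopic termini in another way.
- It starts from 9. Ozonolysis in CH2Cl2 with Ph3P work-up gives the C2-symmetric dialdehyde F9.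
- Treatment with a deficit of Ph3P=CH2 (THF, −78 °C) can give only one mono-olefination product, which is 13. Unreacted F9 is recycled.
- The route is rejoined at 13, and steps 7 and 8 fall away.

**Further compounds**
F1 | step 9 | lithium phenylacetylide | [Li]C#Cc1ccccc1
F2 | step 9 | (3RS,5S,7S)-5,7-bis(tert-butyldimethylsilyloxy)-1-phenyldec-9-en-1-yn-3-ol | C=CC[C@H](O[Si](C)(C)C(C)(C)C)C[C@@H](O[Si](C)(C)C(C)(C)C)CC(O)C#Cc1ccccc1
F3 | step 9 | (5R,7S)-5,7-bis(tert-butyldimethylsilyloxy)-1-phenyldec-9-en-1-yn-3-one | C=CC[C@H](O[Si](C)(C)C(C)(C)C)C[C@@H](O[Si](C)(C)C(C)(C)C)CC(=O)C#Cc1ccccc1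
F4 | step 9 | (3R,5S,7S)-5,7-bis(tert-butyldimethylsilyloxy)-1-phenyldec-9-en-1-yn-3-ol | C=CC[C@H](O[Si](C)(C)C(C)(C)C)C[C@@H](O[Si](C)(C)C(C)(C)C)C[C@@H](O)C#Cc1ccccc1
F5 | step 14 | (2E,5S,7R,9R,10E)-5,7,9-tris(tert-butyldimethylsilyloxy)-11-phenylundeca-2,10-dienal | O=C/C=C/C[C@H](O[Si](C)(C)C(C)(C)C)C[C@@H](O[Si](C)(C)C(C)(C)C)C[C@@H](O[Si](C)(C)C(C)(C)C)/C=C/c1ccccc1
F6 | step 14 | (4R,5E,8S,10R,12R,13E)-8,10,12-tris(tert-butyldimethylsilyloxy)-14-phenyltetradeca-1,5,13-trien-4-yl diisopinocampheylborinate | C=CC[C@H](/C=C/C[C@H](O[Si](C)(C)C(C)(C)C)C[C@@H](O[Si](C)(C)C(C)(C)C)C[C@@H](O[Si](C)(C)C(C)(C)C)/C=C/c1ccccc1)OB([C@H]1C[C@H]2C[C@@H]([C@@H]1C)C2(C)C)[C@H]1C[C@H]2C[C@@H]([C@@H]1C)C2(C)C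
F7 | step 14 | (4R,5E,8S,10R,12R,13E)-8,10,12-tris(tert-butyldimethylsilyloxy)-14-phenyltetradeca-1,5,13-trien-4-ol | C=CC[C@H](/C=C/C[C@H](O[Si](C)(C)C(C)(C)C)C[C@@H](O[Si](C)(C)C(C)(C)C)C[C@@H](O[Si](C)(C)C(C)(C)C)/C=C/c1ccccc1)O
F8 | step 14 | (4R,5E,8S,10R,12R,13E)-8,10,12-tris(tert-butyldimethylsilyloxy)-14-phenyltetradeca-1,5,13-trien-4-yl acrylate | C=CC[C@H](/C=C/C[C@H](O[Si](C)(C)C(C)(C)C)C[C@@H](O[Si](C)(C)C(C)(C)C)C[C@@H](O[Si](C)(C)C(C)(C)C)/C=C/c1ccccc1)OC(=O)C=C
F9 | step 6 | (3R,5R)-3,5-bis(tert-butyldimethylsilyloxy)heptanedial | O=CC[C@H](O[Si](C)(C)C(C)(C)C)C[C@@H](O[Si](C)(C)C(C)(C)C)CC=O
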